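**Retrosynthetic overview**
1. The target is reached from the pentacyclic lactam 47 by hydrogenation, acetylation and acidolysis. The strategy rests on the vicinal quaternary pair C7–C21 where rings C and D meet inside a 1-azabicyclo[5.2.2] unit (bridgeheads N10 and C21; bridges C8–C7, C11–C12 and C33–C31–C29–C28–C27).
2. The five-carbon bridge is read as a pyrrolidine whose N10–C28 bond has been given up. Cutting C8–N10 and C7–C21 and restoring N10–C28 leads to amino acid 44, a hydrindene acid tied through C13 to a hexahydroindolizine, and the forward reaction is a tethered charge-accelerated aza-Claisen shift.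
3. 44 comes from a B-alkyl Suzuki coupling (C13–C14) of indolizine iodide 41 (fragment 2) with iodo ketal acid 18 (fragment 1).
4. Fragment 1: auxiliary-controlled C5, organocatalytic Robinson annulation (C16, ring B), then malonate Michael closure of ring A. Fragment 2: oxazolidinone-controlled C12 and C29/C31, Petasis coupling (C28) with N-alkylation to the pyrrolidine, then ring-closing metathesis to the tetrahydropyridine.
5. Ring order: B, then A; pyrrolidine, then tetrahydropyridine; rings C, D and E together in the key step.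

Key step: step 26

Remark: atom numbers are those of the heavy atoms in the order of the target SMILES; C7 of fragment 1 is carried as an epimer mixture because it becomes trigonal in step 26.

**Fragment 1 (steps 1–10)**

Step 1
Reactants: 1 (R)-4-benzyloxazolidin-2-one; 2 pent-4-enoyl chloride
Product: 3 (R)-4-benzyl-3-(pent-4-enoyl)oxazolidin-2-one
Conditions: n-BuLi, THF, −78 °C; then 2, −78 to 0 °C
Reagents that add atoms: none
Why: N-acylation of the lithiated oxazolidinone installs the Evans auxiliary that will control C5, and no stereocentre is formed.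

Step 2
Reactants: 3; 4 di-tert-butyl 2-methylenemalonate
Product: 5 di-tert-butyl 2-{(S)-2-[(R)-4-benzyl-2-oxooxazolidine-3-carbonyl]pent-4-en-1-yl}malonate
Conditions: TiCl4, iPr2NEt, CH2Cl2, −78 to 0 °C; then 4
Reagents that add atoms: none
Why: The chelated Z titanium enolate should undergo Michael addition to the methylenemalonate on the face away from the benzyl group (Evans auxiliary control), which sets C5.

Step 3
Reactants: 5
Product: 6 1,1-di-tert-butyl 3-methyl (S)-hex-5-ene-1,1,3-tricarboxylate
Conditions: MeMgBr, MeOH, THF, 0 °C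
Reagents that add atoms: methanol (CO)
Why: Magnesium methoxide transesterification cleaves the exocyclic imide carbonyl and returns the auxiliary without touching the C5 centre.

Step 4
Reactants: 6
Product: 7 1,1-di-tert-butyl 3-methyl (R)-5-oxopentane-1,1,3-tricarboxylate
Conditions: O3, CH2Cl2, −78 °C; then PPh3
Reagents that add atoms: ozone ([O-][O+]=O)
Why: Ozonolysis with reductive work-up turns the terminal alkene into the C15 aldehyde and leaves the esters intact.

Step 5
Reactants: 7; 8 but-3-en-2-one
Product: 10 1,1-di-tert-butyl 3-methyl (R)-3-[(S)-4-oxocyclohex-2-en-1-yl]propane-1,1,3-tricarboxylate, via keto aldehyde 9 (not isolated)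
Conditions: 8, (R)-2-[diphenyl(trimethylsilyloxy)methyl]pyrrolidine (10 mol %), 4-nitrophenol (10 mol %), toluene, 4 °C; then p-TsOH·H2O (20 mol %), 40 °C
Reagents that add atoms: none
Why: Enamine Michael addition to the vinyl ketone on the face left open by the diarylmethyl group of the (R)-catalyst should set C16, and acid-promoted aldol condensation closes ring B (organocatalytic Robinson annulation).

Step 6
Reactants: 10
Product: 12 1,1-di-tert-butyl 3-methyl 6-oxo-7-(phenylselanyl)octahydro-1H-indene-1,1,3-tricarboxylate (cis-fused; C7 selenide epimers), via sodium enolate 11 (not isolated)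
Conditions: NaH (1.05 equiv), THF, 0 °C; then PhSeCl, −78 °C
Reagents that add atoms: benzeneselenenyl chloride (Cl[Se]c1ccccc1)
Why: The malonate anion should add 5-exo-trig to C15 of the enone (intramolecular Michael, cis ring fusion enforced by the tether on C16) to close ring A, and the regiodefined enolate is trapped at C14 by selenenylation.

Step 7
Reactants: 12
Product: 14 1,1-di-tert-butyl 3-methyl (3R,3aR)-6-oxo-2,3,3a,4,5,6-hexahydro-1H-indene-1,1,3-tricarboxylate, via selenoxide 13 (not isolated)
Conditions: 30% aq. H2O2, pyridine, CH2Cl2, 0 °C to rt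
Reagents that add atoms: none
Why: Selenoxide syn-elimination can only use the C15 hydrogen, so the C14=C15 enone is regenerated regiospecifically and C15 becomes trigonal.

Step 8
Reactants: 14
Product: 16 (3R,3aR)-3-(methoxycarbonyl)-6-oxo-2,3,3a,4,5,6-hexahydro-1H-indene-1-carboxylic acid (C1 epimers), via malonic diacid 15 (not isolated)
Conditions: TFA, CH2Cl2, rt; then toluene, 100 °C
Reagents that add atoms: none
Why: Acidolysis of both tert-butyl esters followed by thermal decarboxylation of the malonic acid leaves the C7 acid and keeps the methyl ester, so the two carboxyl groups are differentiated.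

Step 9
Reactants: 16
Product: 17 (3R,3aR)-7-iodo-3-(methoxycarbonyl)-6-oxo-2,3,3a,4,5,6-hexahydro-1H-indene-1-carboxylic acid (C1 epimers)
Conditions: I2, pyridine, DMAP (cat.), CH2Cl2, rt
Reagents that add atoms: iodine (II)
Why: Johnson-type α-iodination of the enone should place iodine at C14, with enolisation directed towards the acidic C7–H and away from the C16 centre.

Step 10
Reactants: 17
Product: 18 (3R,3aR)-7-iodo-3-(methoxycarbonyl)-1,2,3,3a,4,5-hexahydrospiro[indene-6,2′-[1,3]dioxolane]-1-carboxylic acid (C1 epimers)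
Conditions: TMSOCH2CH2OTMS, TMSOTf (cat.), CH2Cl2, −78 to −20 °C; aqueous work-up
Reagents that add atoms: 1,2-bis(trimethylsilyloxy)ethane (C[Si](C)(C)OCCO[Si](C)(C)C)
Why: Aprotic Noyori ketalisation at low temperature should mask C19 without moving the iodo-substituted double bond, and the transient silyl ester is cleaved on work-up.

**Fragment 2, amine arm (steps 11–16)**

Step 11
Reactants: 19 3-chloro-2-(chloromethyl)prop-1-ene; 20 benzyl alcohol
Product: 21 benzyl 2-(chloromethyl)allyl ether
Conditions: NaH, THF, 0 °C to rt, 19 in excess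
Reagents that add atoms: none
Why: Williamson etherification with the dichloride in excess should favour mono-substitution.

Step 12
Reactants: 21
Product: 23 3-[(benzyloxy)methyl]but-3-enoic acid, via allylmagnesium chloride 22 (not isolated)
Conditions: Mg turnings, THF, 0 °C, slow addition; then CO2, −78 °C; aq. HCl
Reagents that add atoms: carbon dioxide (O=C=O)
Why: Carboxylation of the symmetrical 2-substituted allyl Grignard reagent can give only one β,γ-unsaturated acid.

Step 13
Reactants: 23; 24 (S)-4-benzyloxazolidin-2-one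
Product: 26 (S)-4-benzyl-3-{3-[(benzyloxy)methyl]but-3-enoyl}oxazolidin-2-one, via mixed pivalic anhydride 25 (not isolated)
Conditions: PivCl, Et3N, THF, −20 °C; then 24, LiCl, −20 °C to rt
Reagents that add atoms: none
Why: Mixed-anhydride acylation under mild base attaches the auxiliary without moving the double bond into conjugation.

Step 14
Reactants: 26
Product: 27 (S)-4-benzyl-3-{(R)-3-[(benzyloxy)methyl]-2-(hydroxymethyl)but-3-enoyl}oxazolidin-2-one
Conditions: TiCl4, iPr2NEt, CH2Cl2, 0 °C; then 1,3,5-trioxane, TiCl4, 0 °C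
Reagents that add atoms: 1,3,5-trioxane (C1OCOCO1)
Why: Hydroxymethylation of the Z titanium enolate at the α-carbon, anti to the benzyl group, sets C12 and differentiates the two one-carbon arms (Evans auxiliary control).

Step 15
Reactants: 27
Product: 28 (R)-3-[(benzyloxy)methyl]-2-(hydroxymethyl)but-3-enamide
Conditions: Me3Al, NH4Cl, CH2Cl2, 0 °C to rt
Reagents that add atoms: ammonium chloride ([NH4+].[Cl-])
Why: Weinreb-type aluminium amide aminolysis, assisted by the β-hydroxyl, should cleave the exocyclic carbonyl and turn the acyl carbon into the future C11.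

Step 16
Reactants: 28
Product: 29 (S)-2-(aminomethyl)-3-[(benzyloxy)methyl]but-3-en-1-ol
Conditions: LiAlH4, THF, reflux; Na2SO4·10H2O work-up
Reagents that add atoms: none
Why: Hydride reduction of the primary amide gives the primary amine without affecting the allyl benzyl ether or the C12 centre.

**Fragment 2, aldehyde arm (steps 17–20)**

Step 17
Reactants: 30 (S)-4-benzyl-3-propionyloxazolidin-2-one; 31 acrolein
Product: 32 (S)-4-benzyl-3-[(2S,3R)-3-hydroxy-2-methylpent-4-enoyl]oxazolidin-2-one
Conditions: Bu2BOTf, iPr2NEt, CH2Cl2, 0 °C; 31, −78 to 0 °C; H2O2, pH 7 buffer, MeOH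
Reagents that add atoms: none
Why: The Evans syn-aldol reaction through the Z boron enolate and a Zimmerman–Traxler transition state sets C31 and C29.

Step 18
Reactants: 32
Product: 33 (2R,3R)-2-methylpent-4-ene-1,3-diol
Conditions: LiBH4, MeOH (1 equiv), THF, 0 °C
Reagents that add atoms: none
Why: Reductive removal of the auxiliary gives the diol whose primary carbon becomes C33.

Step 19
Reactants: 33
Product: 34 (2R,3R)-3-hydroxy-2-methylpent-4-en-1-yl 4-methylbenzenesulfonate
Conditions: TsCl, Et3N, Bu2SnO (2 mol %), CH2Cl2, 0 °C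
Reagents that add atoms: 4-methylbenzenesulfonyl chloride (Cc1ccc(cc1)S(Cl)(=O)=O)
Why: Tin-catalysed sulfonylation should select the primary over the secondary allylic hydroxyl.

Step 20
Reactants: 34
Product: 35 (2R,3S)-3-hydroxy-2-methyl-4-oxobutyl 4-methylbenzenesulfonate
Conditions: O3, CH2Cl2–MeOH, −78 °C; then Me2S; used at once
Reagents that add atoms: ozone ([O-][O+]=O)
Why: Ozonolysis of the vinyl group unmasks the α-hydroxy aldehyde (C28) needed for the borono-Mannich step.

**Fragment 2, assembly (steps 21–24)**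

Step 21
Reactants: 35; 29; 36 (E)-(2-phenylethenyl)boronic acid
Product: 38 (2R,3S,4R)-1-{(S)-3-[(benzyloxy)methyl]-2-(hydroxymethyl)but-3-en-1-yl}-4-methyl-2-[(E)-styryl]pyrrolidin-3-ol, via Petasis amine 37 (not isolated)
Conditions: EtOH–CH2Cl2, rt; then K2CO3, MeCN, 60 °C
Reagents that add atoms: none
Why: In the Petasis borono-Mannich reaction the boronate bound to the α-hydroxyl delivers the styryl group to the iminium ion to give the anti amino alcohol (C28), and the secondary amine then displaces the primary tosylate (5-exo-tet) to form the pyrrolidine.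

Step 22
Reactants: 38
Product: 39 (1S,2R,6S,8aR)-7-[(benzyloxy)methyl]-6-(hydroxymethyl)-2-methyl-1,2,3,5,6,8a-hexahydroindolizin-1-ol
Conditions: p-TsOH·H2O (1.05 equiv), RuCl2(H2IMes)(=CH-C6H4-2-OiPr) (second-generation Hoveyda–Grubbs catalyst, 5 mol %), toluene, 80 °C; aq. NaHCO3
Reagents that add atoms: none
Why: Ring-closing metathesis of the ammonium salt joins the styryl and 1,1-disubstituted alkenes into the trisubstituted C21=C27 bond of the six-membered ring and releases styrene.

Step 23
Reactants: 39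
Product: 40 (1S,2R,6S,8aR)-7-[(benzyloxy)methyl]-6-(iodomethyl)-2-methyl-1,2,3,5,6,8a-hexahydroindolizin-1-ol
Conditions: I2, PPh3, imidazole, CH2Cl2, 0 °C
Reagents that add atoms: iodine (II)
Why: Appel-type iodination should select the primary C13 hydroxyl over the flanked secondary one, and the rigid bicycle disfavours azetidinium formation that would scramble C12.

Step 24
Reactants: 40
Product: 41 (1S,2R,6S,8aR)-7-[(benzyloxy)methyl]-1-[(tert-butyldimethylsilyl)oxy]-6-(iodomethyl)-2-methyl-1,2,3,5,6,8a-hexahydroindolizine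
Conditions: TBSOTf, 2,6-lutidine, CH2Cl2, −78 to 0 °C
Reagents that add atoms: tert-butyldimethylsilyl trifluoromethanesulfonate (CC(C)(C)[Si](C)(C)OS(=O)(=O)C(F)(F)F)
Why: Silylation of the hindered C29 hydroxyl with the silyl triflate protects it against acylation in the key step.

**Union, key step and endgame (steps 25–29)**

Step 25
Reactants: 41; 18
Product: 44 amino acid precursor (C13-linked hydrindene ketal acid–hexahydroindolizine; C7 epimers), via alkyllithium 42 (not isolated), via lithium borinate 43 (not isolated)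
Conditions: 41, t-BuLi (2.1 equiv), Et2O, −78 °C; B-methoxy-9-BBN, THF, −78 °C to rt; then 18, PdCl2(dppf), AsPh3, Cs2CO3, DMF–H2O, rt; pH 6 work-up
Reagents that add atoms: none
Why: Lithium–iodine exchange and capture by the methoxyborane give a B-alkyl borinate that should undergo B-alkyl Suzuki–Miyaura coupling with the vinyl iodide (present as its carboxylate), forming C13–C14 without touching any stereocentre.

Step 26
Reactants: 44
Product: 47 pentacyclic bridged lactam with Z C27=C28 alkene and C19 ketal, via acyloxypyridinium salt 45 (not isolated), via acylammonium enolate 46 (not isolated)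
Conditions: 2-fluoro-1-methylpyridinium p-toluenesulfonate (1.5 equiv), iPr2NEt (4 equiv), MeCN, 60 °C, slow addition of 44 (final 1 mM)
Reagents that add atoms: none
Why: Proposed new method: the carboxylate is converted into the acyloxypyridinium 45, whose C8 (directly or through the vinylketene formed by loss of the acidic allylic C7–H) acylates N10 across an eight-membered array, and deprotonation gives the acylammonium enolate 46, which should undergo a charge-accelerated [3,3] shift through the boat array C7–C8–N10–C28–C27–C21 that forms C7–C21, breaks N10–C28 and is driven by charge cancellation and amide resonance. The closest known reactions are the zwitterionic ketene aza-Claisen ring expansion of 2-vinylpyrrolidines to nine-membered lactams and the boat-type ester-enolate Claisen ring contraction of macrolactones; here the allyl amine unit lies inside the tetrahydropyridine ring, which is why the step is new. Ring C closes by attack of C7 on C21 of the C21=C27 bond (6-exo), ring D (N10–C8–C7–C21–C12–C11) is closed by the same bond as a transannular contraction of the eight-membered acylammonium ring, and ring E is not closed by bond formation but arises when scission of N10–C28 enlarges the pyrrolidine to nine members. C21 is set by the C13 tether on C12, which can deliver C7 only to the C13 face of the alkene, and C7 by the ring-enforced enolate geometry (N10 cis to C15) meeting that same face, so both quaternary centres follow from C12 and the fixed C5/C16 of the hydrindene. The Z geometry of C27=C28 follows from C29 lying anti to the acylated face at C28, with N10 reacting through its cis-fused invertomer. The step needs the shift to outrun intermolecular acylation, ketene [2+2] addition to C21=C27 and dealkylation of 46, which high dilution, the tether and the non-nucleophilic fluoride and tosylate counter-ions should secure.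

Step 27
Reactants: 47
Product: 48 saturated hydroxymethyl lactam (C22 alcohol, C29 silyl ether, C19 ketal)
Conditions: H2 (1 atm), Pd/C (10% palladium on carbon), EtOAc–MeOH, rt
Reagents that add atoms: none
Why: Catalytic hydrogenation should saturate the Z-disubstituted alkene and cleave the benzyl ether, while the tetrasubstituted C14=C15 bond next to the ketal is too hindered to react.

Step 28
Reactants: 48
Product: 49 C22 acetate (C29 silyl ether, C19 ketal)
Conditions: Ac2O, pyridine, DMAP (cat.), CH2Cl2, rt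
Reagents that add atoms: acetic anhydride (CC(=O)OC(C)=O)
Why: DMAP-catalysed acetylation esterifies the only free hydroxyl, the neopentyl primary alcohol at C22.

Step 29
Reactants: 49
Product: 50 CNP0123592.1
Conditions: 48% aq. HF, MeCN, 0 °C to rt
Reagents that add atoms: water (O)
Why: Aqueous HF removes the silyl ether and hydrolyses the allylic ketal to the C19 enone in one operation, and the acetate, methyl ester and lactam survive.

**Compound list**
1 | (R)-4-benzyloxazolidin-2-one | O=C1N[C@H](Cc2ccccc2)CO1 | starting material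
2 | pent-4-enoyl chloride | C=CCCC(Cl)=O | starting material
3 | (R)-4-benzyl-3-(pent-4-enoyl)oxazolidin-2-one | C=CCCC(=O)N1[C@H](Cc2ccccc2)COC1=O | intermediate
4 | di-tert-butyl 2-methylenemalonate | C=C(C(=O)OC(C)(C)C)C(=O)OC(C)(C)C | starting material
5 | di-tert-butyl 2-{(S)-2-[(R)-4-benzyl-2-oxooxazolidine-3-carbonyl]pent-4-en-1-yl}malonate | O=C(N1[C@H](Cc2ccccc2)COC1=O)[C@H](CC(C(=O)OC(C)(C)C)C(=O)OC(C)(C)C)CC=C | intermediate
6 | 1,1-di-tert-butyl 3-methyl (S)-hex-5-ene-1,1,3-tricarboxylate | COC(=O)[C@H](CC(C(=O)OC(C)(C)C)C(=O)OC(C)(C)C)CC=C | intermediate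
7 | 1,1-di-tert-butyl 3-methyl (R)-5-oxopentane-1,1,3-tricarboxylate | COC(=O)[C@H](CC(C(=O)OC(C)(C)C)C(=O)OC(C)(C)C)CC=O | intermediate
8 | but-3-en-2-one | CC(=O)C=C | starting material
9 | 1,1-di-tert-butyl 3-methyl (3R,4R)-4-formyl-7-oxooctane-1,1,3-tricarboxylate | COC(=O)[C@H](CC(C(=O)OC(C)(C)C)C(=O)OC(C)(C)C)[C@H](C=O)CCC(C)=O | intermediate
10 | 1,1-di-tert-butyl 3-methyl (R)-3-[(S)-4-oxocyclohex-2-en-1-yl]propane-1,1,3-tricarboxylate | COC(=O)[C@H](CC(C(=O)OC(C)(C)C)C(=O)OC(C)(C)C)[C@@H]1C=CC(=O)CC1 | intermediate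
11 | sodium enolate of the cis-fused bicyclic ketone (C19 enolate, C14=C19) | COC(=O)[C@@H]1CC(C(=O)OC(C)(C)C)(C(=O)OC(C)(C)C)[C@@H]2C=C([O-])CC[C@H]12.[Na+] | intermediate
12 | 1,1-di-tert-butyl 3-methyl 6-oxo-7-(phenylselanyl)octahydro-1H-indene-1,1,3-tricarboxylate (cis-fused, C7 epimers) | COC(=O)[C@@H]1CC(C(=O)OC(C)(C)C)(C(=O)OC(C)(C)C)[C@@H]2C([Se]c3ccccc3)C(=O)CC[C@H]12 | intermediate
13 | selenoxide of 12 | COC(=O)[C@@H]1CC(C(=O)OC(C)(C)C)(C(=O)OC(C)(C)C)[C@@H]2C([Se](=O)c3ccccc3)C(=O)CC[C@H]12 | intermediate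
14 | 1,1-di-tert-butyl 3-methyl (3R,3aR)-6-oxo-2,3,3a,4,5,6-hexahydro-1H-indene-1,1,3-tricarboxylate | COC(=O)[C@@H]1CC(C(=O)OC(C)(C)C)(C(=O)OC(C)(C)C)C2=CC(=O)CC[C@H]12 | intermediate
15 | (3R,3aR)-3-(methoxycarbonyl)-6-oxo-2,3,3a,4,5,6-hexahydro-1H-indene-1,1-dicarboxylic acid | COC(=O)[C@@H]1CC(C(=O)O)(C(=O)O)C2=CC(=O)CC[C@H]12 | intermediate
16 | (3R,3aR)-3-(methoxycarbonyl)-6-oxo-2,3,3a,4,5,6-hexahydro-1H-indene-1-carboxylic acid (C1 epimers) | COC(=O)[C@@H]1CC(C(=O)O)C2=CC(=O)CC[C@H]12 | intermediate
17 | (3R,3aR)-7-iodo-3-(methoxycarbonyl)-6-oxo-2,3,3a,4,5,6-hexahydro-1H-indene-1-carboxylic acid (C1 epimers) | COC(=O)[C@@H]1CC(C(=O)O)C2=C(I)C(=O)CC[C@H]12 | intermediate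
18 | (3R,3aR)-7-iodo-3-(methoxycarbonyl)-1,2,3,3a,4,5-hexahydrospiro[indene-6,2′-[1,3]dioxolane]-1-carboxylic acid (C1 epimers) | COC(=O)[C@@H]1CC(C(=O)O)C2=C(I)C3(OCCO3)CC[C@H]12 | intermediate
19 | 3-chloro-2-(chloromethyl)prop-1-ene | ClCC(=C)CCl | starting material
20 | benzyl alcohol | OCc1ccccc1 | starting material
21 | benzyl 2-(chloromethyl)allyl ether | ClCC(=C)COCc1ccccc1 | intermediate
22 | {2-[(benzyloxy)methyl]allyl}magnesium chloride | Cl[Mg]CC(=C)COCc1ccccc1 | intermediate
23 | 3-[(benzyloxy)methyl]but-3-enoic acid | OC(=O)CC(=C)COCc1ccccc1 | intermediate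
24 | (S)-4-benzyloxazolidin-2-one | O=C1N[C@@H](Cc2ccccc2)CO1 | starting material
25 | 3-[(benzyloxy)methyl]but-3-enoic pivalic anhydride | CC(C)(C)C(=O)OC(=O)CC(=C)COCc1ccccc1 | intermediate
26 | (S)-4-benzyl-3-{3-[(benzyloxy)methyl]but-3-enoyl}oxazolidin-2-one | O=C(CC(=C)COCc1ccccc1)N1[C@@H](Cc2ccccc2)COC1=O | intermediate
27 | (S)-4-benzyl-3-{(R)-3-[(benzyloxy)methyl]-2-(hydroxymethyl)but-3-enoyl}oxazolidin-2-one | O=C(N1[C@@H](Cc2ccccc2)COC1=O)[C@@H](CO)C(=C)COCc1ccccc1 | intermediate
28 | (R)-3-[(benzyloxy)methyl]-2-(hydroxymethyl)but-3-enamide | NC(=O)[C@@H](CO)C(=C)COCc1ccccc1 | intermediate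
29 | (S)-2-(aminomethyl)-3-[(benzyloxy)methyl]but-3-en-1-ol | NC[C@@H](CO)C(=C)COCc1ccccc1 | intermediate
30 | (S)-4-benzyl-3-propionyloxazolidin-2-one | CCC(=O)N1[C@@H](Cc2ccccc2)COC1=O | starting material
31 | acrolein | C=CC=O | starting material
32 | (S)-4-benzyl-3-[(2S,3R)-3-hydroxy-2-methylpent-4-enoyl]oxazolidin-2-one | O=C(N1[C@@H](Cc2ccccc2)COC1=O)[C@@H](C)[C@H](O)C=C | intermediate
33 | (2R,3R)-2-methylpent-4-ene-1,3-diol | C=C[C@@H](O)[C@H](C)CO | intermediate
34 | (2R,3R)-3-hydroxy-2-methylpent-4-en-1-yl 4-methylbenzenesulfonate | C=C[C@@H](O)[C@H](C)COS(=O)(=O)c1ccc(C)cc1 | intermediate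
35 | (2R,3S)-3-hydroxy-2-methyl-4-oxobutyl 4-methylbenzenesulfonate | O=C[C@@H](O)[C@H](C)COS(=O)(=O)c1ccc(C)cc1 | intermediate
36 | (E)-(2-phenylethenyl)boronic acid | OB(O)/C=C/c1ccccc1 | starting material
37 | (2R,3S,4R,E)-4-({(S)-3-[(benzyloxy)methyl]-2-(hydroxymethyl)but-3-en-1-yl}amino)-3-hydroxy-2-methyl-6-phenylhex-5-en-1-yl 4-methylbenzenesulfonate | OC[C@H](CN[C@H](/C=C/c1ccccc1)[C@@H](O)[C@H](C)COS(=O)(=O)c1ccc(C)cc1)C(=C)COCc1ccccc1 | intermediate
38 | (2R,3S,4R)-1-{(S)-3-[(benzyloxy)methyl]-2-(hydroxymethyl)but-3-en-1-yl}-4-methyl-2-[(E)-styryl]pyrrolidin-3-ol | OC[C@H](CN1C[C@@H](C)[C@H](O)[C@H]1/C=C/c1ccccc1)C(=C)COCc1ccccc1 | intermediate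
39 | (1S,2R,6S,8aR)-7-[(benzyloxy)methyl]-6-(hydroxymethyl)-2-methyl-1,2,3,5,6,8a-hexahydroindolizin-1-ol | OC[C@@H]1CN2C[C@@H](C)[C@H](O)[C@H]2C=C1COCc1ccccc1 | intermediate
40 | (1S,2R,6S,8aR)-7-[(benzyloxy)methyl]-6-(iodomethyl)-2-methyl-1,2,3,5,6,8a-hexahydroindolizin-1-ol | IC[C@@H]1CN2C[C@@H](C)[C@H](O)[C@H]2C=C1COCc1ccccc1 | intermediate
41 | (1S,2R,6S,8aR)-7-[(benzyloxy)methyl]-1-[(tert-butyldimethylsilyl)oxy]-6-(iodomethyl)-2-methyl-1,2,3,5,6,8a-hexahydroindolizine | IC[C@@H]1CN2C[C@@H](C)[C@H](O[Si](C)(C)C(C)(C)C)[C@H]2C=C1COCc1ccccc1 | intermediate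
42 | C13 alkyllithium from 41 | [Li]C[C@@H]1CN2C[C@@H](C)[C@H](O[Si](C)(C)C(C)(C)C)[C@H]2C=C1COCc1ccccc1 | intermediate
43 | lithium B-alkyl-B-methoxy-9-borabicyclo[3.3.1]nonan-9-uide (alkyl = C13 of 42) | [Li+].CO[B-]1(C[C@@H]2CN3C[C@@H](C)[C@H](O[Si](C)(C)C(C)(C)C)[C@H]3C=C2COCc2ccccc2)C2CCCC1CCC2 | intermediate
44 | amino acid precursor: C13-linked hydrindene ketal acid–hexahydroindolizine (C5, C16, C12, C28, C29, C31 as in SMILES; C7 epimers) | COC(=O)[C@@H]1CC(C(=O)O)C2=C(C[C@@H]3CN4C[C@@H](C)[C@H](O[Si](C)(C)C(C)(C)C)[C@H]4C=C3COCc5ccccc5)C6(OCCO6)CC[C@H]12 | intermediate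
45 | 2-acyloxy-1-methylpyridinium p-toluenesulfonate of 44 | COC(=O)[C@@H]1CC(C(=O)Oc7cccc[n+]7C)C2=C(C[C@@H]3CN4C[C@@H](C)[C@H](O[Si](C)(C)C(C)(C)C)[C@H]4C=C3COCc5ccccc5)C6(OCCO6)CC[C@H]12.Cc1ccc(cc1)S(=O)(=O)[O-] | intermediate
46 | acylammonium enolate zwitterion (N10–C8 bond, C7=C8 enolate, N10 cis to C15) | COC(=O)[C@@H]1C/C(=C(\[O-])%10)C2=C(C[C@@H]3C[N@+]%104C[C@@H](C)[C@H](O[Si](C)(C)C(C)(C)C)[C@H]4C=C3COCc5ccccc5)C6(OCCO6)CC[C@H]12 | intermediate
47 | pentacyclic bridged lactam with Z C27=C28 alkene, C22 benzyl ether, C29 silyl ether, C19 ketal | COC(=O)[C@@H]1C[C@@]23C(=O)N4C[C@@H](CC5=C2[C@@H]1CCC56OCCO6)[C@]3(COCc7ccccc7)/C=C\[C@@H](O[Si](C)(C)C(C)(C)C)[C@H](C)C4 | intermediate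
48 | saturated lactam with free C22 hydroxyl, C29 silyl ether, C19 ketal | COC(=O)[C@@H]1C[C@@]23C(=O)N4C[C@@H](CC5=C2[C@@H]1CCC56OCCO6)[C@]3(CO)CC[C@@H](O[Si](C)(C)C(C)(C)C)[C@H](C)C4 | intermediate
49 | C22 acetate with C29 silyl ether and C19 ketal | COC(=O)[C@@H]1C[C@@]23C(=O)N4C[C@@H](CC5=C2[C@@H]1CCC56OCCO6)[C@]3(COC(C)=O)CC[C@@H](O[Si](C)(C)C(C)(C)C)[C@H](C)C4 | intermediate
50 | CNP0123592.1 | COC(=O)[C@@H]1C[C@@]23C(=O)N4C[C@@H](CC5=C2[C@@H]1CCC5=O)[C@]3(COC(C)=O)CC[C@@H](O)[C@H](C)C4 | target

**Step count**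
Total: 29 steps. Longest linear sequence: 15 steps (steps 11–16, 21–24, 25–29; equally steps 1–10, 25–29).

**Steps most likely to fail**

1. Step 26 (proposed new method). The allylic N10–C28 bond is held inside the tetrahydropyridine ring at a small angle to the C21=C27 π system, so the acylammonium enolate may not reach the boat geometry and may instead be dealkylated, add as a ketene to the alkene, or revert to the amino acid. A fallback by known reactions sets out from 44 and returns at 47. The acid is esterified (TMSCHN2, MeOH–toluene) to the dimethyl ester F1. A von Braun-type cleavage with 2,2,2-trichloroethyl chloroformate (K2CO3, MeCN, 60 °C) breaks the allylic N10–C28 bond and gives the nine-membered N-carbamate allylic chloride F2. The C7 ester enolate (KN(SiMe3)2, THF, −78 °C, with Pd(PPh3)4 as catalyst) is then alkylated intramolecularly at C21 (allylic alkylation, six-membered ring C, alkene shifted to C27=C28 and cis within the nine-membered ring) to give the cyclised carbamate F3. Finally Zn dust in AcOH removes the carbamate, and warming in toluene lets the freed secondary amine close the lactam onto the C8 ester to give 47.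

2. Step 25. Oxidative addition and transmetalation at the tetrasubstituted vinyl iodide flanked by the ketal may be slow, so that protodeboronation or β-hydride elimination of the alkyl borinate takes over. The fallback sets out from 41 and 18 (as its sodium salt) and returns at 44. It joins the two iodides directly by nickel-catalysed reductive cross-electrophile coupling (NiBr2(dme), 4,4′-di-tert-butyl-2,2′-bipyridine, Mn powder, DMA, rt), which needs no organolithium or organoboron intermediate and makes no new compound.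

3. Step 6. Proton exchange of the bicyclic enolate before selenenylation would lose the regiocontrol, and retro-Michael opening or dienolate formation could erode C16. The fallback sets out from 10 and returns at 14. Thiophenol is added to the enone (PhSH, Et3N, CH2Cl2) to give the β-phenylthio ketone F4. Chlorination at sulfur-bearing C15 and loss of HCl (N-chlorosuccinimide, CCl4, then Et3N) give the 3-(phenylthio)enone F5. NaH in THF then lets the malonate close ring A by addition–elimination at C15 with loss of thiophenolate, which returns the C14=C15 enone 14 directly.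

**Further compounds**
F1 | step 26 | dimethyl ester of 44 (C8 methyl ester) | COC(=O)[C@@H]1CC(C(=O)OC)C2=C(C[C@@H]3CN4C[C@@H](C)[C@H](O[Si](C)(C)C(C)(C)C)[C@H]4C=C3COCc5ccccc5)C6(OCCO6)CC[C@H]12
F2 | step 26 | nine-membered N-(2,2,2-trichloroethoxycarbonyl) azacycle with C28 allylic chloride (N10–C28 cleaved) | COC(=O)[C@@H]1CC(C(=O)OC)C2=C(C[C@@H]3CN(C(=O)OCC(Cl)(Cl)Cl)C[C@@H](C)[C@H](O[Si](C)(C)C(C)(C)C)[C@@H](Cl)/C=C3/COCc5ccccc5)C6(OCCO6)CC[C@H]12
F3 | step 26 | C7–C21 cyclised N-(2,2,2-trichloroethoxycarbonyl) diester with Z C27=C28 alkene | COC(=O)[C@@H]1C[C@@]2(C(=O)OC)C3=C(C[C@@H]4CN(C(=O)OCC(Cl)(Cl)Cl)C[C@@H](C)[C@H](O[Si](C)(C)C(C)(C)C)/C=C\[C@]24COCc5ccccc5)C6(OCCO6)CC[C@H]13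
F0 | step 25 | none | none
F4 | step 6 | 3-(phenylthio)cyclohexanone adduct of 10 (C15 sulfide epimers) | COC(=O)[C@H](CC(C(=O)OC(C)(C)C)C(=O)OC(C)(C)C)[C@@H]1C(Sc2ccccc2)CC(=O)CC1
F5 | step 6 | 3-(phenylthio)cyclohex-2-enone derived from 10 | COC(=O)[C@H](CC(C(=O)OC(C)(C)C)C(=O)OC(C)(C)C)[C@@H]1C(Sc2ccccc2)=CC(=O)CC1
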